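**Retrosynthetic overview**
1. Target 15 ⇐ desilylation of (S)-ketone 14 ⇐ Pd-catalysed decarboxylative asymmetric protonation of allyl enol carbonate 13 (C3 set last) ⇐ 1,4-reduction/O-acylation of silylated isoflavone 11.
2. Isoflavone 10 ⇐ one-pot polyketide-type recyclisation of pyrone ketone 6 after C-formylation: a Claisen closure makes ring A and hemiacetalisation/dehydration makes ring C in the same flask.
3. 6 ⇐ C-acylation of the triacetic acid lactone (5) dianion with Weinreb arylacetamide 4 (C4–C4a bond).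
4. 4 ⇐ Pd α-arylation of a Reformatsky reagent with aryl bromide 3 ⇐ ortho-C-prenylation of 4-bromo-3-methoxyphenol (1).
5. Ring order: ring B is bought as the arene; rings A and C are formed together in step 5; no ring is made afterwards.

Assumption: C3 is (S) as read from the SMILES; only 1 and 5 are numbered starting materials, and small electrophiles (prenyl bromide, silylating agents, the bromo Weinreb acetamide, ethyl formate, allyl chloroformate) are listed as reagents.

**Route**

Step 1
Reactants: 1 4-bromo-3-methoxyphenol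
Product: 2 4-bromo-5-methoxy-2-(3-methylbut-2-en-1-yl)phenol
Conditions: NaH (1.05 equiv), toluene, 0 °C → rt; prenyl bromide (1.1 equiv), rt, 16 h
Reagents that add atoms: prenyl bromide (1-bromo-3-methylbut-2-ene), CC(C)=CCBr
Why: ortho-C-alkylation of a sodium phenoxide in a non-polar solvent (the tight ion pair directs the allylic bromide to carbon), with the para position blocked by Br and C6 less hindered than C2, so the prenyl group enters next to OH and para to OMe; the minor C2 isomer and O-ether are removed by chromatography.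

Step 2
Reactants: 2 4-bromo-5-methoxy-2-(3-methylbut-2-en-1-yl)phenol
Product: 3 [4-bromo-5-methoxy-2-(3-methylbut-2-en-1-yl)phenoxy](tert-butyl)dimethylsilane
Conditions: TBSCl, imidazole, DMF, rt
Reagents that add atoms: tert-butyldimethylsilyl chloride (TBSCl), CC(C)(C)[Si](C)(C)Cl
Why: standard silylation of a phenol (silyl ether formation), masking the acidic OH for the organozinc and polyanion steps.

Step 3
Reactants: 3 [4-bromo-5-methoxy-2-(3-methylbut-2-en-1-yl)phenoxy](tert-butyl)dimethylsilane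
Product: 4 2-[4-(tert-butyldimethylsilyloxy)-2-methoxy-5-(3-methylbut-2-en-1-yl)phenyl]-N-methoxy-N-methylacetamide
Conditions: BrCH2C(O)N(OMe)Me, Zn dust (TMSCl-activated), THF, rt; then 3, Pd(dba)2 (2 mol %), Q-Phos (2 mol %), THF, 65 °C
Reagents that add atoms: 2-bromo-N-methoxy-N-methylacetamide, BrCC(=O)N(C)OC
Why: Pd-catalysed α-arylation of a zinc amide enolate (Reformatsky reagent; Negishi-type C(sp2)–C(sp3) coupling), which tolerates the silyl ether and the trisubstituted alkene and gives the arylacetic Weinreb amide directly.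

Step 4
Reactants: 4 2-[4-(tert-butyldimethylsilyloxy)-2-methoxy-5-(3-methylbut-2-en-1-yl)phenyl]-N-methoxy-N-methylacetamide; 5 4-hydroxy-6-methyl-2H-pyran-2-one (triacetic acid lactone)
Product: 6 6-{3-[4-(tert-butyldimethylsilyloxy)-2-methoxy-5-(3-methylbut-2-en-1-yl)phenyl]-2-oxopropyl}-4-hydroxy-2H-pyran-2-one
Conditions: 5 (1.5 equiv), LDA (3.1 equiv), THF, −78 → −20 °C; then 4, −78 → 0 °C; aq. HCl
Reagents that add atoms: none
Why: C-acylation of the triacetic acid lactone dianion at its 6-methyl carbanion by a Weinreb amide (polyanion acylation), the chelated tetrahedral adduct releasing the ketone only on work-up so that neither over-addition nor quenching of the dianion by the product occurs.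

Step 5
Reactants: 6 6-{3-[4-(tert-butyldimethylsilyloxy)-2-methoxy-5-(3-methylbut-2-en-1-yl)phenyl]-2-oxopropyl}-4-hydroxy-2H-pyran-2-one
Product: 10 5,7-dihydroxy-3-[4-hydroxy-2-methoxy-5-(3-methylbut-2-en-1-yl)phenyl]-4H-chromen-4-one, via formyl ketone 7 (not isolated), via triketo ester 8 (not isolated), via acylphloroglucinol 9 (not isolated)
Conditions: LDA (3.3 equiv), THF, −78 → −20 °C; HCO2Et (1.3 equiv), −78 → 0 °C; then Mg(OMe)2 (8 equiv), MeOH, 65 °C, 16 h; then AcOH (excess), 60 °C, 1 h
Reagents that add atoms: ethyl formate, CCOC=O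
Why: Proposed new method: the tri-anion of 6 is C-formylated at its least stabilised (benzylic) carbanion to give 7, Mg(OMe)2 then opens the pyrone to the chelated triketo ester 8, whose C6 carbanion attacks the ester carbonyl in a Claisen (not aldol) cyclisation because the C7 ketone and the formyl carbon are both deactivated as a β-oxido-enone anion, giving acylphloroglucinol 9 (ring A, silyl ether methanolysed), and on acidification an ortho OH adds to the freed aldehyde and water is lost (ring C); the closest known reaction types are the Mg(OMe)2-mediated recyclisation of 6-(2-oxoalkyl)-4-hydroxy-2-pyrones to acylphloroglucinols (biomimetic Claisen cyclisation of 3,5,7-triketo esters) and the formyl-deoxybenzoin ring closure of the ethyl formate isoflavone synthesis; no stereocentre is formed.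

Step 6
Reactants: 10 5,7-dihydroxy-3-[4-hydroxy-2-methoxy-5-(3-methylbut-2-en-1-yl)phenyl]-4H-chromen-4-one
Product: 11 5,7-bis(triisopropylsilyloxy)-3-[2-methoxy-5-(3-methylbut-2-en-1-yl)-4-(triisopropylsilyloxy)phenyl]-4H-chromen-4-one
Conditions: TIPSOTf (3.6 equiv), 2,6-lutidine, CH2Cl2, 0 → 40 °C
Reagents that add atoms: triisopropylsilyl trifluoromethanesulfonate (TIPSOTf), CC(C)[Si](C(C)C)(C(C)C)OS(=O)(=O)C(F)(F)F
Why: silylation of phenols with a silyl triflate, which caps all three OH groups including the H-bonded 5-OH so that no acidic proton is present in the enolate steps, the bulky TIPS group at O5 resisting 1,5-O→O silyl transfer to the neighbouring enolate oxygen.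

Step 7
Reactants: 11 5,7-bis(triisopropylsilyloxy)-3-[2-methoxy-5-(3-methylbut-2-en-1-yl)-4-(triisopropylsilyloxy)phenyl]-4H-chromen-4-one
Product: 13 allyl 5,7-bis(triisopropylsilyloxy)-3-[2-methoxy-5-(3-methylbut-2-en-1-yl)-4-(triisopropylsilyloxy)phenyl]-2H-chromen-4-yl carbonate, via lithium enolate 12 (not isolated)
Conditions: L-Selectride (1.2 equiv), THF, −78 °C, 45 min; allyl chloroformate (2 equiv), −78 → 0 °C
Reagents that add atoms: allyl chloroformate, C=CCOC(=O)Cl
Why: conjugate (1,4-) hydride reduction of the chromone enone by a bulky trialkylborohydride followed by O-acylation of the resulting enolate with a chloroformate (enol carbonate formation), with no stereocentre fixed yet.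

Step 8
Reactants: 13 allyl 5,7-bis(triisopropylsilyloxy)-3-[2-methoxy-5-(3-methylbut-2-en-1-yl)-4-(triisopropylsilyloxy)phenyl]-2H-chromen-4-yl carbonate
Product: 14 (3S)-5,7-bis(triisopropylsilyloxy)-3-[2-methoxy-5-(3-methylbut-2-en-1-yl)-4-(triisopropylsilyloxy)phenyl]chroman-4-one
Conditions: Pd2(dba)3 (5 mol %), (CF3)3-t-BuPHOX (12.5 mol %, enantiomer that gives 3S), Meldrum's acid (2.5 equiv), 1,4-dioxane, 40 °C
Reagents that add atoms: none
Why: Pd-catalysed decarboxylative asymmetric protonation (ionisation of the allyl carbonate, loss of CO2, then enantioselective C-protonation of the PHOX–Pd enolate by Meldrum's acid, which also scavenges the allyl group), a reaction type established for 2′-methoxy-isoflavanones; C3 is set here as (S) by the ligand, whose required form is assigned from the sense of induction in the first run.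

Step 9
Reactants: 14 (3S)-5,7-bis(triisopropylsilyloxy)-3-[2-methoxy-5-(3-methylbut-2-en-1-yl)-4-(triisopropylsilyloxy)phenyl]chroman-4-one
Product: 15 (3S)-5,7-dihydroxy-3-[4-hydroxy-2-methoxy-5-(3-methylbut-2-en-1-yl)phenyl]chroman-4-one
Conditions: KHF2 (6 equiv), MeOH, rt, 3–6 h
Reagents that add atoms: none
Why: fluoride-mediated cleavage of aryl silyl ethers under mildly acidic conditions, which leaves the prenyl alkene untouched and does not enolise the α-aryl ketone, so C3 stays (S).

**Compound list**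
1 | 4-bromo-3-methoxyphenol | COc1cc(O)ccc1Br | starting material
2 | 4-bromo-5-methoxy-2-(3-methylbut-2-en-1-yl)phenol | COc1cc(O)c(CC=C(C)C)cc1Br | intermediate
3 | [4-bromo-5-methoxy-2-(3-methylbut-2-en-1-yl)phenoxy](tert-butyl)dimethylsilane | COc1cc(O[Si](C)(C)C(C)(C)C)c(CC=C(C)C)cc1Br | intermediate
4 | 2-[4-(tert-butyldimethylsilyloxy)-2-methoxy-5-(3-methylbut-2-en-1-yl)phenyl]-N-methoxy-N-methylacetamide | COc1cc(O[Si](C)(C)C(C)(C)C)c(CC=C(C)C)cc1CC(=O)N(C)OC | intermediate
5 | 4-hydroxy-6-methyl-2H-pyran-2-one (triacetic acid lactone) | CC1=CC(O)=CC(=O)O1 | starting material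
6 | 6-{3-[4-(tert-butyldimethylsilyloxy)-2-methoxy-5-(3-methylbut-2-en-1-yl)phenyl]-2-oxopropyl}-4-hydroxy-2H-pyran-2-one | COc1cc(O[Si](C)(C)C(C)(C)C)c(CC=C(C)C)cc1CC(=O)CC1=CC(O)=CC(=O)O1 | intermediate
7 | 6-{3-[4-(tert-butyldimethylsilyloxy)-2-methoxy-5-(3-methylbut-2-en-1-yl)phenyl]-4-hydroxy-2-oxobut-3-en-1-yl}-4-hydroxy-2H-pyran-2-one (α-formyl ketone, enol form, geometry not fixed) | COc1cc(O[Si](C)(C)C(C)(C)C)c(CC=C(C)C)cc1C(=CO)C(=O)CC1=CC(O)=CC(=O)O1 | intermediate
8 | methyl 8-[4-(tert-butyldimethylsilyloxy)-2-methoxy-5-(3-methylbut-2-en-1-yl)phenyl]-9-hydroxy-3,5,7-trioxonon-8-enoate (present as its Mg chelate) | COC(=O)CC(=O)CC(=O)CC(=O)C(=CO)c1cc(CC=C(C)C)c(O[Si](C)(C)C(C)(C)C)cc1OC | intermediate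
9 | 3-hydroxy-2-[4-hydroxy-2-methoxy-5-(3-methylbut-2-en-1-yl)phenyl]-1-(2,4,6-trihydroxyphenyl)prop-2-en-1-one | COc1cc(O)c(CC=C(C)C)cc1C(=CO)C(=O)c1c(O)cc(O)cc1O | intermediate
10 | 5,7-dihydroxy-3-[4-hydroxy-2-methoxy-5-(3-methylbut-2-en-1-yl)phenyl]-4H-chromen-4-one | COc1cc(O)c(CC=C(C)C)cc1C1=COc2cc(O)cc(O)c2C1=O | intermediate
11 | 5,7-bis(triisopropylsilyloxy)-3-[2-methoxy-5-(3-methylbut-2-en-1-yl)-4-(triisopropylsilyloxy)phenyl]-4H-chromen-4-one | COc1cc(O[Si](C(C)C)(C(C)C)C(C)C)c(CC=C(C)C)cc1C1=COc2cc(O[Si](C(C)C)(C(C)C)C(C)C)cc(O[Si](C(C)C)(C(C)C)C(C)C)c2C1=O | intermediate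
12 | lithium 5,7-bis(triisopropylsilyloxy)-3-[2-methoxy-5-(3-methylbut-2-en-1-yl)-4-(triisopropylsilyloxy)phenyl]-2H-chromen-4-olate | COc1cc(O[Si](C(C)C)(C(C)C)C(C)C)c(CC=C(C)C)cc1C1=C([O-])c2c(O[Si](C(C)C)(C(C)C)C(C)C)cc(O[Si](C(C)C)(C(C)C)C(C)C)cc2OC1.[Li+] | intermediate
13 | allyl 5,7-bis(triisopropylsilyloxy)-3-[2-methoxy-5-(3-methylbut-2-en-1-yl)-4-(triisopropylsilyloxy)phenyl]-2H-chromen-4-yl carbonate | COc1cc(O[Si](C(C)C)(C(C)C)C(C)C)c(CC=C(C)C)cc1C1=C(OC(=O)OCC=C)c2c(O[Si](C(C)C)(C(C)C)C(C)C)cc(O[Si](C(C)C)(C(C)C)C(C)C)cc2OC1 | intermediate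
14 | (3S)-5,7-bis(triisopropylsilyloxy)-3-[2-methoxy-5-(3-methylbut-2-en-1-yl)-4-(triisopropylsilyloxy)phenyl]chroman-4-one | COc1cc(O[Si](C(C)C)(C(C)C)C(C)C)c(CC=C(C)C)cc1[C@H]1COc2cc(O[Si](C(C)C)(C(C)C)C(C)C)cc(O[Si](C(C)C)(C(C)C)C(C)C)c2C1=O | intermediate
15 | (3S)-5,7-dihydroxy-3-[4-hydroxy-2-methoxy-5-(3-methylbut-2-en-1-yl)phenyl]chroman-4-one (CNP0265203.1) | COc1cc(O)c(CC=C(C)C)cc1[C@H]1COc2cc(O)cc(O)c2C1=O | target

**Totals**
Total step count: 9. Longest linear sequence: 9 steps (1 → 15; 5 enters at step 4).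

**Three steps most likely to fail, with fallbacks**

Most at risk is step 5. The Claisen closure may stall on the highly charged formylated chain, or the formyl group may be lost under methoxide. The fallback separates the two ring closures and sets out from 6. Heating 6 with Mg(OMe)2 in MeOH without prior formylation gives, by the precedented Claisen recyclisation (silyl ether lost), the deoxybenzoin 2-[4-hydroxy-2-methoxy-5-(3-methylbut-2-en-1-yl)phenyl]-1-(2,4,6-trihydroxyphenyl)ethan-1-one F1. C2 is then inserted and ring C closed with N-formylimidazole (CDI/HCO2H) in THF at rt, passing through 9 and coming back to the route at 10.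

Second is step 4. The dianion of 5 may deprotonate the benzylic CH2 of 4 instead of adding to the amide. The fallback replaces acylation by aldol addition and oxidation; it sets out from 4 and 5. DIBAL-H at −78 °C reduces 4 to 2-[4-(tert-butyldimethylsilyloxy)-2-methoxy-5-(3-methylbut-2-en-1-yl)phenyl]acetaldehyde F2. The dianion of 5 adds to it at −78 °C (carbonyl addition outruns proton transfer) to give racemic 6-{3-[4-(tert-butyldimethylsilyloxy)-2-methoxy-5-(3-methylbut-2-en-1-yl)phenyl]-2-hydroxypropyl}-4-hydroxy-2H-pyran-2-one F3. Dess–Martin oxidation of the secondary alcohol comes back to the route at 6.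

Third is step 8. The 5-silyloxy group crowds the Pd enolate, which has not been tested in this protonation, so the ee may be low; trapping in step 7 may also be sluggish for the same reason. The fallback bypasses steps 7 and 8 and sets out from 11. Transfer hydrogenation with RuCl[(S,S)-TsDPEN](p-cymene) and HCO2H/Et3N reduces the C2=C3 bond, then reduces the base-epimerising ketone with dynamic kinetic resolution, giving cis-(3S,4S)-5,7-bis(triisopropylsilyloxy)-3-[2-methoxy-5-(3-methylbut-2-en-1-yl)-4-(triisopropylsilyloxy)phenyl]chroman-4-ol F4. Buffered Dess–Martin oxidation (NaHCO3, CH2Cl2, 0 °C) of the benzylic alcohol, without touching C3, comes back to the route at 14.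

**Further compounds**
F1 | step 5 | 2-[4-hydroxy-2-methoxy-5-(3-methylbut-2-en-1-yl)phenyl]-1-(2,4,6-trihydroxyphenyl)ethan-1-one | COc1cc(O)c(CC=C(C)C)cc1CC(=O)c1c(O)cc(O)cc1O
F2 | step 4 | 2-[4-(tert-butyldimethylsilyloxy)-2-methoxy-5-(3-methylbut-2-en-1-yl)phenyl]acetaldehyde | COc1cc(O[Si](C)(C)C(C)(C)C)c(CC=C(C)C)cc1CC=O
F3 | step 4 | 6-{3-[4-(tert-butyldimethylsilyloxy)-2-methoxy-5-(3-methylbut-2-en-1-yl)phenyl]-2-hydroxypropyl}-4-hydroxy-2H-pyran-2-one (racemic) | COc1cc(O[Si](C)(C)C(C)(C)C)c(CC=C(C)C)cc1CC(O)CC1=CC(O)=CC(=O)O1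
F4 | step 8 | (3S,4S)-5,7-bis(triisopropylsilyloxy)-3-[2-methoxy-5-(3-methylbut-2-en-1-yl)-4-(triisopropylsilyloxy)phenyl]chroman-4-ol | COc1cc(O[Si](C(C)C)(C(C)C)C(C)C)c(CC=C(C)C)cc1[C@H]1COc2cc(O[Si](C(C)C)(C(C)C)C(C)C)cc(O[Si](C(C)C)(C(C)C)C(C)C)c2[C@H]1O
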